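**Retrosynthetic overview**

1. Rings: A = prenylated benzene ring, B = second benzene ring, C = oxepine, D = dihydropyran, E = cyclobutane, F = cyclopentane. Order of formation: D (step 2), E and F together (step 3), C last (step 10).
2. Ring C is disconnected at the C–C bond between its enol-ether carbon that carries the cyclobutane and the ring A carbon para to the ring A hydroxyl. The precursor is a 6-aryl-dihydropyran (rings D/E/F complete) whose aryl group is ring B, carrying ring A as an ortho-aryloxy substituent.
3. Enabling feature: the two non-aromatic carbons of ring C form an enol ether, and one of them bears the ring D oxygen. An electrophile at the other carbon leaves an oxygen-stabilised cation that ring A closes to a six-membered spiro-xanthene; the same oxygen lone pair then drives a 1,2-shift of ring A (electron-rich through its para oxygen), which expands that ring to the seven-membered ring C.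
4. The enol ether comes from the tricyclic lactone (rings D/E/F) and the aryllithium of a diaryl ether bromide. The lactone comes from (R)-linalool by esterification, ring-closing metathesis and a copper-catalysed [2+2] photocycloaddition, in which the linalool carbinol carbon fixes the other three stereocentres.
5. The diaryl ether comes from 4-prenylresorcinol and silylated 4-bromo-3-iodophenol by Ullmann coupling.

Key step: step 10

Remark: the quaternary carbinol carbon of the target is R and maps onto C3 of (R)-(−)-linalool with unchanged CIP order, so (R)-linalool of high enantiomeric purity supplies the absolute configuration; 4-bromo-3-iodophenol is taken as a catalogue compound.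

**Route**

Step 1
Reactants: 1 (R)-linalool; 2 but-3-enoic acid
Product: 3 (3R)-3,7-dimethylocta-1,6-dien-3-yl but-3-enoate
Conditions: DCC, DMAP (0.2 equiv), CH2Cl2, 0 °C to rt
Reagents that add atoms: none
Why: Steglich esterification acylates the hindered tertiary allylic alcohol under neutral conditions; low temperature and sub-stoichiometric DMAP should keep the β,γ-double bond out of conjugation, and the carbinol stereocentre is not touched.

Step 2
Reactants: 3 (3R)-3,7-dimethylocta-1,6-dien-3-yl but-3-enoate
Product: 4 (6R)-6-methyl-6-(4-methylpent-3-en-1-yl)-3,6-dihydro-2H-pyran-2-one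
Conditions: second-generation Grubbs catalyst [RuCl2(=CHPh)(H2IMes)(PCy3)] (5 mol%), 1,4-benzoquinone (10 mol%), CH2Cl2 (0.005 M), 40 °C
Reagents that add atoms: none
Why: Ring-closing metathesis of the two monosubstituted alkenes should close ring D as the six-membered lactone, since the catalyst loads at the unhindered butenoate terminus and the trisubstituted prenyl alkene is a poor partner.

Step 3
Reactants: 4 (6R)-6-methyl-6-(4-methylpent-3-en-1-yl)-3,6-dihydro-2H-pyran-2-one
Product: 5 (1R,3S,6R,10R)-2,2,6-trimethyl-7-oxatricyclo[4.3.1.0(3,10)]decan-8-one (tricyclic lactone, rings D/E/F)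
Conditions: (CuOTf)2·C6H6 (10 mol%), Et2O, hν (254 nm, quartz), rt
Reagents that add atoms: none
Why: Salomon–Kochi copper-catalysed intramolecular [2+2] photocycloaddition of the 1,6-diene can only give the cis-fused bicyclo[3.2.0]heptane; the tether starts at the quaternary (R)-carbon and reaches the cis ring alkene from one face only, so this centre sets the three new stereocentres (all ring fusions cis, ring oxygen on the cyclobutane side).

Step 4
Reactants: 6 resorcinol; 7 2-methylbut-3-en-2-ol
Product: 8 4-(3-methylbut-2-en-1-yl)benzene-1,3-diol
Conditions: BF3·OEt2 (0.3 equiv), 1,4-dioxane, rt; 6 in excess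
Reagents that add atoms: none
Why: Friedel–Crafts prenylation by the allyl cation from the tertiary allylic alcohol should go to the 4-position, which is ortho/para to both hydroxyls and less hindered than the 2-position; a short contact time limits chroman formation.

Step 5
Reactants: 9 4-bromo-3-iodophenol
Product: 10 (4-bromo-3-iodophenoxy)tri(propan-2-yl)silane
Conditions: chlorotri(propan-2-yl)silane, imidazole, DMF, rt
Reagents that add atoms: chlorotri(propan-2-yl)silane, CC(C)[Si](Cl)(C(C)C)C(C)C
Why: Standard silylation of a phenol gives a bulky silyl ether that survives the Ullmann base and the organolithium step.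

Step 6
Reactants: 8 4-(3-methylbut-2-en-1-yl)benzene-1,3-diol; 10 (4-bromo-3-iodophenoxy)tri(propan-2-yl)silane
Product: 11 5-[2-bromo-5-(triisopropylsilyloxy)phenoxy]-2-(3-methylbut-2-en-1-yl)phenol
Conditions: CuI (10 mol%), N,N-dimethylglycine (30 mol%), Cs2CO3, 1,4-dioxane, 90 °C; 8 in excess
Reagents that add atoms: none
Why: In this Ullmann diaryl ether coupling copper should insert into the C–I bond in preference to the C–Br bond, and the hydroxyl para to the prenyl group should react because the other one is flanked by the prenyl substituent.

Step 7
Reactants: 11 5-[2-bromo-5-(triisopropylsilyloxy)phenoxy]-2-(3-methylbut-2-en-1-yl)phenol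
Product: 12 {4-bromo-3-[4-(3-methylbut-2-en-1-yl)-3-(triisopropylsilyloxy)phenoxy]phenoxy}tri(propan-2-yl)silane
Conditions: iPr3SiOTf, 2,6-lutidine, CH2Cl2, 0 °C
Reagents that add atoms: tri(propan-2-yl)silyl trifluoromethanesulfonate, CC(C)[Si](OS(=O)(=O)C(F)(F)F)(C(C)C)C(C)C
Why: The silyl triflate silylates the hindered ortho-prenyl phenol; the bulky group later also shields the ring A position between the two oxygens.

Step 8
Reactants: 12 bis(silyl) diaryl ether bromide; 5 tricyclic lactone
Product: 14 aryl lactol (cyclic hemiketal of the tricyclic core; anomer mixture), via aryllithium 13 (not isolated)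
Conditions: n-BuLi, THF, −78 °C; then 5, −78 °C; then H2O
Reagents that add atoms: none
Why: Bromine–lithium exchange and addition of the aryllithium to the δ-lactone should stop at the tetrahedral lithium hemiketal at −78 °C, as in C-aryl glycoside synthesis; the new hemiketal centre is removed in the next step.

Step 9
Reactants: 14 aryl lactol
Product: 15 6-aryl-dihydropyran (8-aryl-2,2,6-trimethyl-7-oxatricyclo[4.3.1.0(3,10)]dec-8-ene, ring fusion as in 5; aryl = ring B carrying the ring A aryloxy group)
Conditions: (CF3CO)2O, 2,6-lutidine (4 equiv), CH2Cl2, −40 to 0 °C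
Reagents that add atoms: none
Why: Trifluoroacetylation of the hemiketal hydroxyl and E1 loss through the aryl-stabilised oxocarbenium ion, deprotonated at once by the excess base, is the known dehydration of C-aryl lactols to 1-aryl glycal-type enol ethers; no stereocentre is affected.

Step 10
Reactants: 15 6-aryl-dihydropyran
Product: 17 bis(triisopropylsilyl) ether of the target, via spiro-xanthene iodane 16 (not isolated)
Conditions: PhI(OCOCF3)2 (1.05 equiv), 2,6-di-tert-butylpyridine (2.5 equiv), CH2Cl2/(CF3)2CHOH 9:1, −40 to 0 °C
Reagents that add atoms: none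
Why: Proposed new method: PhI(OCOCF3)2 should attack the β-carbon of the 2-aryl enol ether from the face away from the gem-dimethylcyclobutane and give a β-iodanyl oxocarbenium ion, whose cationic carbon is captured, anti to the iodane, by the ring A carbon para to the silyloxy group (6-exo-trig Friedel–Crafts closure of the transient spiro-xanthene 16). The aryl bond just formed is then antiperiplanar to the C–I bond, so loss of PhI is accompanied by a 1,2-shift of ring A, pushed by the lone pair of the ring D oxygen, which expands the six-membered xanthene ring to the seven-membered ring C (a ring expansion, not a Baldwin-type closure); loss of the proton at the migration terminus then restores the now tetrasubstituted enol ether. The closest known reactions are the PhI(OH)OTs-mediated oxidative 1,2-aryl shift and ring expansion of 1,1-diarylalkenes and alkylidene benzocycloalkenes, trivalent-iodine oxidative cyclisations with aryl migration, and the Wagner–Meerwein route from 9-xanthenyl carbinols to dibenzo[b,f]oxepines. No stereocentre is created in the product, because both transient sp3 centres return to sp2, and the four existing ones do not carry the charge. The step needs attack of the oxidant on the enol ether (the most nucleophilic π-bond, well above the prenyl alkene), Friedel–Crafts attack through the ring A carbon para and not ortho to the bulky silyloxy group, and migration of ring A instead of ring B or a cyclobutane bond; the anti addition geometry (only ring A is antiperiplanar to the leaving group) and the oxygen-assisted, phenonium-type shift should secure this. The hindered pyridine buffer and the low temperature are meant to protect the acid-sensitive tertiary enol ether and the prenyl group.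

Step 11
Reactants: 17 bis(triisopropylsilyl) ether of the target
Product: 18 target CNP0185814.1
Conditions: Bu4NF, AcOH, THF, 0 °C to rt
Reagents that add atoms: none
Why: Fluoride should cleave both aryl silyl ethers; buffering with acetic acid avoids strongly basic phenoxides, and neither the enol ether nor the prenyl group reacts.

**Compound list**

1 | (R)-(−)-linalool, (3R)-3,7-dimethylocta-1,6-dien-3-ol | C=C[C@](C)(O)CCC=C(C)C | starting material
2 | but-3-enoic acid | C=CCC(=O)O | starting material
3 | (3R)-3,7-dimethylocta-1,6-dien-3-yl but-3-enoate | C=CCC(=O)O[C@](C)(CCC=C(C)C)C=C | intermediate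
4 | (6R)-6-methyl-6-(4-methylpent-3-en-1-yl)-3,6-dihydro-2H-pyran-2-one | O=C1CC=C[C@@](C)(CCC=C(C)C)O1 | intermediate
5 | (1R,3S,6R,10R)-2,2,6-trimethyl-7-oxatricyclo[4.3.1.0(3,10)]decan-8-one | O=C1C[C@@H]2[C@H]3[C@H](CC[C@@]3(C)O1)C2(C)C | intermediate
6 | resorcinol | Oc1cccc(O)c1 | starting material
7 | 2-methylbut-3-en-2-ol | CC(C)(O)C=C | starting material
8 | 4-(3-methylbut-2-en-1-yl)benzene-1,3-diol | CC(C)=CCc1ccc(O)cc1O | intermediate
9 | 4-bromo-3-iodophenol | Oc1ccc(Br)c(I)c1 | starting material
10 | (4-bromo-3-iodophenoxy)tri(propan-2-yl)silane | CC(C)[Si](Oc1ccc(Br)c(I)c1)(C(C)C)C(C)C | intermediate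
11 | 5-[2-bromo-5-(triisopropylsilyloxy)phenoxy]-2-(3-methylbut-2-en-1-yl)phenol | CC(C)=CCc1ccc(Oc2cc(O[Si](C(C)C)(C(C)C)C(C)C)ccc2Br)cc1O | intermediate
12 | {4-bromo-3-[4-(3-methylbut-2-en-1-yl)-3-(triisopropylsilyloxy)phenoxy]phenoxy}tri(propan-2-yl)silane | CC(C)=CCc1ccc(Oc2cc(O[Si](C(C)C)(C(C)C)C(C)C)ccc2Br)cc1O[Si](C(C)C)(C(C)C)C(C)C | intermediate
13 | aryllithium from 12 (lithium in place of bromine) | CC(C)=CCc1ccc(Oc2cc(O[Si](C(C)C)(C(C)C)C(C)C)ccc2[Li])cc1O[Si](C(C)C)(C(C)C)C(C)C | intermediate (not isolated)
14 | aryl lactol: 8-aryl-8-hydroxy-2,2,6-trimethyl-7-oxatricyclo[4.3.1.0(3,10)]decane, anomer mixture, ring fusion as in 5 | CC(C)=CCc1ccc(Oc2cc(O[Si](C(C)C)(C(C)C)C(C)C)ccc2C2(O)C[C@@H]3[C@H]4[C@H](CC[C@@]4(C)O2)C3(C)C)cc1O[Si](C(C)C)(C(C)C)C(C)C | intermediate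
15 | 6-aryl-dihydropyran: 8-aryl-2,2,6-trimethyl-7-oxatricyclo[4.3.1.0(3,10)]dec-8-ene, ring fusion as in 5 | CC(C)=CCc1ccc(Oc2cc(O[Si](C(C)C)(C(C)C)C(C)C)ccc2C2=C[C@@H]3[C@H]4[C@H](CC[C@@]4(C)O2)C3(C)C)cc1O[Si](C(C)C)(C(C)C)C(C)C | intermediate
16 | spiro-xanthene iodane: spiro[xanthene-9,2'-pyran] with the phenyl(trifluoroacetoxy)iodanyl group on the pyran carbon next to the spiro centre, ring A anti to iodine | CC(C)=CCc1cc2c(cc1O[Si](C(C)C)(C(C)C)C(C)C)Oc1cc(O[Si](C(C)C)(C(C)C)C(C)C)ccc1[C@@]21[C@H](I(c5ccccc5)OC(=O)C(F)(F)F)[C@@H]2[C@H]3[C@H](CC[C@@]3(C)O1)C2(C)C | intermediate (not isolated)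
17 | bis(triisopropylsilyl) ether of the target | CC(C)=CCc1cc2c(cc1O[Si](C(C)C)(C(C)C)C(C)C)Oc1cc(O[Si](C(C)C)(C(C)C)C(C)C)ccc1C1=C2[C@@H]2[C@H]3[C@H](CC[C@@]3(C)O1)C2(C)C | intermediate
18 | CNP0185814.1 | CC(C)=CCc1cc2c(cc1O)Oc1cc(O)ccc1C1=C2[C@@H]2[C@H]3[C@H](CC[C@@]3(C)O1)C2(C)C | target

**Step count**

Total: 11 steps. Longest linear sequence: 7 steps (for example steps 4, 6, 7, 8, 9, 10, 11).

**Steps most likely to fail**

Step 10 (Proposed new method). The cascade could fail through attack of the oxidant on the prenyl alkene or the silyloxyarenes, deprotonation to an unreactive alkenyliodonium salt, Friedel–Crafts attack syn to the iodane followed by migration of ring B, migration of a cyclobutane bond, or acid-induced cleavage of the tertiary enol ether. The fallback sets out from 15 and closes the ring by known palladium chemistry. Compound 15 would be brominated at the enol-ether β-carbon (NBS, 2,6-lutidine, CH2Cl2, −78 °C; bromination and dehydrobromination as for 2-bromoglycals) to give the bromo enol ether F1. F1 would then be cyclised by intramolecular direct C–H arylation of ring A (Pd(OAc)2, PCy3·HBF4, K2CO3, pivalic acid, DMA, 100 °C), with the bulky silyloxy group shielding the position between the two oxygens. This returns to the route at 17.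

Step 3. The photocycloaddition could fail through poor chelation of the copper ion by the lactone diene or through competing photolysis of the β,γ-unsaturated lactone.

Step 9. The dehydration could fail through diversion of the oxocarbenium ion, either by premature Friedel–Crafts capture by ring A or by opening to the hydroxy ketone followed by ionisation of the tertiary alcohol next to the cyclobutane. The fallback makes the enol ether without a cationic intermediate and sets out from 5 and 12. Lactone 5 would be converted (KN(SiMe3)2, (PhO)2P(O)Cl, THF/HMPA, −78 °C) into the ketene acetal phosphate F2. Aryllithium 13 (from 12, n-BuLi, THF, −78 °C) would be transmetalated with ZnCl2 to the arylzinc chloride F3 and coupled with F2 (Pd(PPh3)4, THF, 50 °C; Negishi coupling of a lactone-derived enol phosphate). This returns to the route at 15.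

**Further compounds**

F1 | step 10 | bromo enol ether (15 with bromine on the enol-ether β-carbon) | CC(C)=CCc1ccc(Oc2cc(O[Si](C(C)C)(C(C)C)C(C)C)ccc2C2=C(Br)[C@@H]3[C@H]4[C@H](CC[C@@]4(C)O2)C3(C)C)cc1O[Si](C(C)C)(C(C)C)C(C)C
F2 | step 9 | ketene acetal diphenyl phosphate of lactone 5 | O=P(Oc1ccccc1)(Oc1ccccc1)OC1=C[C@@H]2[C@H]3[C@H](CC[C@@]3(C)O1)C2(C)C
F3 | step 9 | arylzinc chloride from 12 (ZnCl in place of bromine) | CC(C)=CCc1ccc(Oc2cc(O[Si](C(C)C)(C(C)C)C(C)C)ccc2[Zn]Cl)cc1O[Si](C(C)C)(C(C)C)C(C)C
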